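**Retrosynthetic overview** (macrolide numbering: C1 = lactone carbonyl, C13 = carbinol carbon bearing the ethyl group)
1. Lactone C1–O bond ⇒ acylketene from a tert-butyl β-keto ester; C1–C2 come from tert-butyl propanoate by Claisen condensation onto a C3 ester.
2. C10–C11 ⇒ C10 enol triflate + E-alkenylalane from (R)-pent-1-yn-3-ol and Me3Al (C11–C13).
3. C4–C5 ⇒ diethyl 2-hydroxymalonate + E-allylic bromide; the two ester arms at C4 are then told apart by an enantioselective mono-reduction.
4. C5–C10 with all three branch carbons ⇒ 2,4,6-trimethylpyrylium: MeMgBr dearomatisation to a 2H-pyran, ring opening to the Z-dienone, asymmetric CuH 1,4-reduction (C8), SeO2 oxidation of the E-methyl (C5).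
5. Ring order: pyrylium ring opened (steps 1–2), dioxolane protecting ring (step 7), 14-membered lactone closed in step 10.

Assumption 1: C2 lies between two carbonyls and is configurationally labile, so the isolated (2S) epimer is taken to be the thermodynamic one and is reached by equilibration.
Assumption 2: (R)-pent-1-yn-3-ol is bought enantiopure; the sense of induction in steps 2 and 7 is not assigned in advance, and the first run shows which ligand antipode leads to the drawn configuration.

**Step 1**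
Reactants: 1 2,4,6-trimethylpyrylium tetrafluoroborate
Product: 2 2,2,4,6-tetramethyl-2H-pyran
Conditions: MeMgBr (1.05 equiv), Et2O, −40 → 0 °C; cold aq. NaHCO3
Reagents that add atoms: methylmagnesium bromide, C[Mg]Br
Why: Nucleophilic dearomatisation: Grignard reagents add at the 2-position of 2,4,6-trialkylpyrylium salts to give 2H-pyrans, so the five ring carbons and three methyls become C6–C10 with their branch carbons and the gem-dimethyl carbon becomes C6 (one of its methyls is later C5).

**Step 2**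
Reactants: 2 2,2,4,6-tetramethyl-2H-pyran
Product: 4 (4R)-4,6-dimethylhept-5-en-2-one, via (Z)-dienone 3 (not isolated)
Conditions: Cu(OAc)2 (3 mol%), DTBM-SEGPHOS (3.3 mol%, enantiomer selected for the R ketone), (MeO)2MeSiH (1.2 equiv), t-BuOH (1.2 equiv), toluene, 30 °C, 24 h
Reagents that add atoms: none
Why: Proposed new method: the 2H-pyran equilibrates at 30 °C by 6π-electrocyclic ring opening with dienone 3, whose enone geometry is fixed as Z by the ring, and ligated CuH should reduce only this minor valence isomer 1,4 at the β,β-disubstituted enone carbon (the δ-carbon is fully substituted and the diene is twisted, which disfavours 1,6-delivery), the bisphosphine choosing the enone face and so setting C8 as R; the closest known reaction type is the CuH/chiral bisphosphine conjugate reduction of geometrically pure acyclic β,β-disubstituted enones.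

**Step 3**
Reactants: 4 (4R)-4,6-dimethylhept-5-en-2-one
Product: 5 (4R)-4,6-dimethylhepta-1,5-dien-2-yl trifluoromethanesulfonate
Conditions: LiN(i-Pr)2 (1.1 equiv), THF, −78 °C; PhNTf2 (1.15 equiv), −78 → 0 °C
Reagents that add atoms: N-phenylbis(trifluoromethanesulfonimide), O=S(=O)(N(c1ccccc1)S(=O)(=O)C(F)(F)F)C(F)(F)F
Why: Kinetic deprotonation of the methyl ketone on the methyl side and O-triflation (enol triflate formation) turns the former ring methyl into the exocyclic methylene and C10 into a coupling site, without touching C8.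

**Step 4**
Reactants: 5 (4R)-4,6-dimethylhepta-1,5-dien-2-yl trifluoromethanesulfonate
Product: 6 (4R,5E)-7-hydroxy-4,6-dimethylhepta-1,5-dien-2-yl trifluoromethanesulfonate
Conditions: SeO2 (0.5 equiv), t-BuOOH (3 equiv), salicylic acid (10 mol%), CH2Cl2, 0 °C → rt
Reagents that add atoms: selenium dioxide, O=[Se]=O; tert-butyl hydroperoxide, CC(C)(C)OO
Why: SeO2/t-BuOOH allylic oxidation (ene reaction then [2,3]-sigmatropic shift) hydroxylates the E-methyl of a gem-dimethyl trisubstituted alkene with high E-selectivity, which fixes the C6=C7 geometry, while the electron-poor enol triflate alkene does not react.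

**Step 5**
Reactants: 6 (4R,5E)-7-hydroxy-4,6-dimethylhepta-1,5-dien-2-yl trifluoromethanesulfonate
Product: 7 (4R,5E)-7-bromo-4,6-dimethylhepta-1,5-dien-2-yl trifluoromethanesulfonate
Conditions: CBr4 (1.3 equiv), PPh3 (1.3 equiv), CH2Cl2, 0 °C
Reagents that add atoms: carbon tetrabromide, BrC(Br)(Br)Br
Why: Appel bromination of the primary allylic alcohol is an SN2 displacement at CH2, so the E-alkene and C8 are untouched.

**Step 6**
Reactants: 7 (4R,5E)-7-bromo-4,6-dimethylhepta-1,5-dien-2-yl trifluoromethanesulfonate; 8 diethyl 2-hydroxymalonate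
Product: 9 diethyl 2-hydroxy-2-[(2E,4R)-2,4-dimethyl-6-{[(trifluoromethyl)sulfonyl]oxy}hepta-2,6-dien-1-yl]propanedioate
Conditions: 8 (1.2 equiv), NaH (1.15 equiv), THF/DMF (4:1), 0 °C; then 7, 0 °C → rt
Reagents that add atoms: none
Why: Malonate alkylation: the C–H of the hydroxymalonate is far more acidic than its O–H, so the sodium enolate forms and is C-alkylated by the primary allylic bromide (SN2), which makes the C4–C5 bond and leaves C4 prochiral with two equivalent ester arms.

**Step 7**
Reactants: 9 diethyl 2-hydroxy-2-[(2E,4R)-2,4-dimethyl-6-{[(trifluoromethyl)sulfonyl]oxy}hepta-2,6-dien-1-yl]propanedioate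
Product: 12 ethyl (4R)-4-[(2E,4R)-2,4-dimethyl-6-{[(trifluoromethyl)sulfonyl]oxy}hepta-2,6-dien-1-yl]-2,2-dimethyl-1,3-dioxolane-4-carboxylate, via bis-silyl ether 10 (not isolated), via diol ester 11 (not isolated)
Conditions: Et2Zn (10 mol%), C2-symmetric 2,6-bis{[2-(hydroxydiphenylmethyl)piperidin-1-yl]methyl}-4-methylphenol (5 mol%, of the handedness required for 12), (MeO)2MeSiH (4 equiv), THF, 0 °C → rt; then CSA (0.3 equiv), MeOH, Me2C(OMe)2 (10 equiv), rt
Reagents that add atoms: 2,2-dimethoxypropane, COC(C)(C)OC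
Why: Proposed new method: the free tertiary hydroxyl is silylated in the flask by the Zn–H/silane couple, so the catalyst meets an α-siloxy-α-alkyl malonate whose two ethoxycarbonyl groups differ only by their position at C4, and the dinuclear zinc hydride held in the chiral tetradentate pocket should chelate the malonate and reduce only the pro-S ester (the resulting alkoxide is inert to further reduction), which sets C4 as R before acidic methanol frees the diol and 2,2-dimethoxypropane closes the acetonide; the closest known reaction type is the dinuclear-zinc-catalysed desymmetrising hydrosilylation of α,α-disubstituted malonic esters.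

**Step 8**
Reactants: 12 ethyl (4R)-4-[(2E,4R)-2,4-dimethyl-6-{[(trifluoromethyl)sulfonyl]oxy}hepta-2,6-dien-1-yl]-2,2-dimethyl-1,3-dioxolane-4-carboxylate; 13 (R)-pent-1-yn-3-ol
Product: 15 ethyl (4R)-4-[(2E,4R,7E,9R)-9-hydroxy-2,4,8-trimethyl-6-methylideneundeca-2,7-dien-1-yl]-2,2-dimethyl-1,3-dioxolane-4-carboxylate, via alkenylalane 14 (not isolated)
Conditions: 13 (1.5 equiv), Me3Al (4.5 equiv), Cp2ZrCl2 (0.4 equiv), CH2Cl2, 0 °C → rt, 24 h; volatiles removed in vacuo; THF, ZnCl2 (1.5 equiv), Pd(PPh3)4 (5 mol%), 12 (1.0 equiv), rt → 45 °C; aq. potassium sodium tartrate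
Reagents that add atoms: trimethylaluminium, C[Al](C)C
Why: Negishi carboalumination adds methyl and aluminium syn across the alkyne (methyl to the internal carbon) to give the E-alkenylalane, which after Al→Zn exchange couples with the enol triflate under zerovalent palladium catalysis with retention (Negishi coupling), forming C10–C11 and the E-C11=C12 diene while C13 is carried in unchanged from 13.

**Step 9**
Reactants: 15 ethyl (4R)-4-[(2E,4R,7E,9R)-9-hydroxy-2,4,8-trimethyl-6-methylideneundeca-2,7-dien-1-yl]-2,2-dimethyl-1,3-dioxolane-4-carboxylate; 16 tert-butyl propanoate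
Product: 17 tert-butyl 3-{(4R)-4-[(2E,4R,7E,9R)-9-hydroxy-2,4,8-trimethyl-6-methylideneundeca-2,7-dien-1-yl]-2,2-dimethyl-1,3-dioxolan-4-yl}-2-methyl-3-oxopropanoate (C2 epimers)
Conditions: 16 (5 equiv), LiN(i-Pr)2 (5 equiv), THF, −78 °C, 30 min; then 15, −78 → 0 °C; aq. NH4Cl
Reagents that add atoms: none
Why: Crossed Claisen condensation: the non-enolisable, α-oxygen-activated ethyl ester is acylated by lithio tert-butyl propanoate (the excess base covers the free C13 hydroxyl and the acidic product), giving the β-keto ester with C2 still unfixed.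

**Step 10**
Reactants: 17 tert-butyl 3-{(4R)-4-[(2E,4R,7E,9R)-9-hydroxy-2,4,8-trimethyl-6-methylideneundeca-2,7-dien-1-yl]-2,2-dimethyl-1,3-dioxolan-4-yl}-2-methyl-3-oxopropanoate
Product: 19 spiro-acetonide of 20 (acetone acetal of the C4 hydroxyl/hydroxymethyl diol; C2 epimer mixture), via acylketene 18 (not isolated)
Conditions: toluene, 110 °C, syringe-pump addition over 8 h to 0.5 mM, then 2 h
Reagents that add atoms: none
Why: Thermal loss of tert-butanol from the β-keto ester gives the acylketene, which at high dilution is trapped by the C13 hydroxyl (acylketene macrolactonisation) to close the 14-membered β-keto lactone, the acetonide keeping both C4 oxygens from competing.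

**Step 11**
Reactants: 19 spiro-acetonide of 20
Product: 20 (3S,5R,7E,9R,12E,14R)-14-ethyl-5-hydroxy-5-(hydroxymethyl)-3,7,9,13-tetramethyl-11-methylidene-1-oxacyclotetradeca-7,12-diene-2,4-dione
Conditions: AcOH/H2O (4:1), 40 °C, 3–6 h
Reagents that add atoms: none
Why: Mild acid hydrolysis of the isopropylidene acetal frees the tertiary hydroxyl and the hydroxymethyl group, and the same protic medium equilibrates C2 through the enol to the thermodynamically preferred 2S epimer (thermodynamic control at a doubly activated centre).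

**Compound list**
1 | 2,4,6-trimethylpyrylium tetrafluoroborate | Cc1cc(C)[o+]c(C)c1.F[B-](F)(F)F | starting material
2 | 2,2,4,6-tetramethyl-2H-pyran | CC1=CC(C)=CC(C)(C)O1 | intermediate
3 | (3Z)-4,6-dimethylhepta-3,5-dien-2-one | CC(=O)/C=C(C)\C=C(C)C | intermediate (not isolated)
4 | (4R)-4,6-dimethylhept-5-en-2-one | CC(C)=C[C@H](C)CC(C)=O | intermediate
5 | (4R)-4,6-dimethylhepta-1,5-dien-2-yl trifluoromethanesulfonate | CC(C)=C[C@H](C)CC(=C)OS(=O)(=O)C(F)(F)F | intermediate
6 | (4R,5E)-7-hydroxy-4,6-dimethylhepta-1,5-dien-2-yl trifluoromethanesulfonate | OC/C(C)=C/[C@H](C)CC(=C)OS(=O)(=O)C(F)(F)F | intermediate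
7 | (4R,5E)-7-bromo-4,6-dimethylhepta-1,5-dien-2-yl trifluoromethanesulfonate | BrC/C(C)=C/[C@H](C)CC(=C)OS(=O)(=O)C(F)(F)F | intermediate
8 | diethyl 2-hydroxymalonate | CCOC(=O)C(O)C(=O)OCC | starting material
9 | diethyl 2-hydroxy-2-[(2E,4R)-2,4-dimethyl-6-{[(trifluoromethyl)sulfonyl]oxy}hepta-2,6-dien-1-yl]propanedioate | CCOC(=O)C(O)(C(=O)OCC)C/C(C)=C/[C@H](C)CC(=C)OS(=O)(=O)C(F)(F)F | intermediate
10 | ethyl (2R,4E,6R)-2-{[dimethoxy(methyl)silyl]oxy}-2-({[dimethoxy(methyl)silyl]oxy}methyl)-4,6-dimethyl-8-{[(trifluoromethyl)sulfonyl]oxy}nona-4,8-dienoate | CCOC(=O)[C@](O[Si](C)(OC)OC)(CO[Si](C)(OC)OC)C/C(C)=C/[C@H](C)CC(=C)OS(=O)(=O)C(F)(F)F | intermediate (not isolated)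
11 | ethyl (2R,4E,6R)-2-hydroxy-2-(hydroxymethyl)-4,6-dimethyl-8-{[(trifluoromethyl)sulfonyl]oxy}nona-4,8-dienoate | CCOC(=O)[C@](O)(CO)C/C(C)=C/[C@H](C)CC(=C)OS(=O)(=O)C(F)(F)F | intermediate (not isolated)
12 | ethyl (4R)-4-[(2E,4R)-2,4-dimethyl-6-{[(trifluoromethyl)sulfonyl]oxy}hepta-2,6-dien-1-yl]-2,2-dimethyl-1,3-dioxolane-4-carboxylate | CCOC(=O)[C@@]1(C/C(C)=C/[C@H](C)CC(=C)OS(=O)(=O)C(F)(F)F)COC(C)(C)O1 | intermediate
13 | (R)-pent-1-yn-3-ol | C#C[C@@H](CC)O | starting material
14 | dimethylaluminium (1E,3R)-1-(dimethylalumanyl)-2-methylpent-1-en-3-olate | C[Al](C)/C=C(\C)[C@@H](CC)O[Al](C)C | intermediate (not isolated)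
15 | ethyl (4R)-4-[(2E,4R,7E,9R)-9-hydroxy-2,4,8-trimethyl-6-methylideneundeca-2,7-dien-1-yl]-2,2-dimethyl-1,3-dioxolane-4-carboxylate | CCOC(=O)[C@@]1(C/C(C)=C/[C@H](C)CC(=C)/C=C(\C)[C@@H](CC)O)COC(C)(C)O1 | intermediate
16 | tert-butyl propanoate | CCC(=O)OC(C)(C)C | starting material
17 | tert-butyl 3-{(4R)-4-[(2E,4R,7E,9R)-9-hydroxy-2,4,8-trimethyl-6-methylideneundeca-2,7-dien-1-yl]-2,2-dimethyl-1,3-dioxolan-4-yl}-2-methyl-3-oxopropanoate (C2 epimers) | CC(C(=O)OC(C)(C)C)C(=O)[C@@]1(C/C(C)=C/[C@H](C)CC(=C)/C=C(\C)[C@@H](CC)O)COC(C)(C)O1 | intermediate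
18 | 3-{(4R)-4-[(2E,4R,7E,9R)-9-hydroxy-2,4,8-trimethyl-6-methylideneundeca-2,7-dien-1-yl]-2,2-dimethyl-1,3-dioxolan-4-yl}-2-methylprop-1-ene-1,3-dione (acylketene) | CC(=C=O)C(=O)[C@@]1(C/C(C)=C/[C@H](C)CC(=C)/C=C(\C)[C@@H](CC)O)COC(C)(C)O1 | intermediate (not isolated)
19 | spiro-acetonide of 20: 2,2-dimethyl-1,3-dioxolane spiro-fused at C4 of the macrolactone through the C4 oxygen and the hydroxymethyl oxygen (4R,8R,13R; 6E,11E; C2 epimers) | C=C1/C=C(\C)[C@@H](CC)OC(=O)C(C)C(=O)[C@@]2(OC(C)(C)OC2)C/C(C)=C/[C@H](C)C1 | intermediate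
20 | (3S,5R,7E,9R,12E,14R)-14-ethyl-5-hydroxy-5-(hydroxymethyl)-3,7,9,13-tetramethyl-11-methylidene-1-oxacyclotetradeca-7,12-diene-2,4-dione | C=C1/C=C(\C)[C@@H](CC)OC(=O)[C@@H](C)C(=O)[C@](O)(CO)C/C(C)=C/[C@H](C)C1 | target

**Totals**
Total step count: 11. Longest linear sequence: 11 steps (1 → 20); compounds 8, 13 and 16 are bought and enter directly.

**Three steps most likely to fail**

Step 2 (CuH reduction of the pyran/dienone pair; low dienone concentration, uncertain enantioselectivity). The fallback sets out from 2 and comes back at 4, and replaces catalyst control by relay from a carbinol. Pyran 2, through its open form 3, is reduced at the carbonyl with the R-selective alcohol dehydrogenase from Lactobacillus kefir (NADP+, i-PrOH, pH 7 buffer, 30 °C) to (2R,3Z)-4,6-dimethylhepta-3,5-dien-2-ol F1. Hydroxyl-directed hydrogenation with [Ir(cod)(PCy3)(py)]PF6 (2 mol%) and H2 in CH2Cl2 at 0 °C then adds hydrogen to the allylic C3=C4 bond from the hydroxyl face of the A(1,3)-minimised conformer of this Z-allylic alcohol, giving (2R,4R)-4,6-dimethylhept-5-en-2-ol F2. Dess–Martin oxidation removes the relay centre and returns ketone 4.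

Step 7 (enantioselective mono-reduction of the hydroxymalonate; free hydroxyl and asymmetric induction untested).

Step 9 (Claisen condensation on an α-quaternary ester in the presence of a free hydroxyl). The fallback sets out from 12 and comes back at 17, building the β-keto ester by aldol addition and oxidation before the C13 hydroxyl is present. Ester 12 is reduced with i-Bu2AlH (CH2Cl2, −78 °C) to (4R)-4-[(2E,4R)-2,4-dimethyl-6-{[(trifluoromethyl)sulfonyl]oxy}hepta-2,6-dien-1-yl]-2,2-dimethyl-1,3-dioxolane-4-carbaldehyde F3. Aldol addition of lithio tert-butyl propanoate (from 16, −78 °C) gives the tert-butyl 3-hydroxy-2-methyl-3-(dioxolan-4-yl)propanoate F4 as a diastereomer mixture, and Dess–Martin oxidation gives the tert-butyl 2-methyl-3-oxo-3-(dioxolan-4-yl)propanoate F5, still carrying the enol triflate. The carboalumination/Negishi coupling of step 8 is then run on F5 with 13 (one extra equivalent of alane is consumed by the acidic β-keto ester) and delivers 17.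

**Further compounds**
F1 | step 2 | (2R,3Z)-4,6-dimethylhepta-3,5-dien-2-ol | C[C@@H](O)/C=C(C)\C=C(C)C
F2 | step 2 | (2R,4R)-4,6-dimethylhept-5-en-2-ol | CC(C)=C[C@H](C)C[C@@H](C)O
F3 | step 9 | (4R)-4-[(2E,4R)-2,4-dimethyl-6-{[(trifluoromethyl)sulfonyl]oxy}hepta-2,6-dien-1-yl]-2,2-dimethyl-1,3-dioxolane-4-carbaldehyde | O=C[C@@]1(C/C(C)=C/[C@H](C)CC(=C)OS(=O)(=O)C(F)(F)F)COC(C)(C)O1
F4 | step 9 | tert-butyl 3-{(4R)-4-[(2E,4R)-2,4-dimethyl-6-{[(trifluoromethyl)sulfonyl]oxy}hepta-2,6-dien-1-yl]-2,2-dimethyl-1,3-dioxolan-4-yl}-3-hydroxy-2-methylpropanoate | CC(C(=O)OC(C)(C)C)C(O)[C@@]1(C/C(C)=C/[C@H](C)CC(=C)OS(=O)(=O)C(F)(F)F)COC(C)(C)O1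
F5 | step 9 | tert-butyl 3-{(4R)-4-[(2E,4R)-2,4-dimethyl-6-{[(trifluoromethyl)sulfonyl]oxy}hepta-2,6-dien-1-yl]-2,2-dimethyl-1,3-dioxolan-4-yl}-2-methyl-3-oxopropanoate | CC(C(=O)OC(C)(C)C)C(=O)[C@@]1(C/C(C)=C/[C@H](C)CC(=C)OS(=O)(=O)C(F)(F)F)COC(C)(C)O1
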